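## Analysis of the target

The target is one cyclohexane ring. In quinic acid numbering, C1 carries the tertiary hydroxyl O1 and the carboxyl carbon C7, C3, C4 and C5 carry O3, O4 and O5, and C2 and C6 are methylenes. There are four stereocentres: O1, O3 and O4 lie on one face and O5 and C7 on the other. In the preferred chair O1 and O3 are axial and C7, O4 and O5 equatorial, so O4/O5 are trans, O3/O4 cis, and O5 is cis to C7. O4 and O5 carry (E)-p-coumaroyl esters, while O1, O3, the carboxyl group and both phenols are free. The sensitive points are base-induced acyl migration among O3, O4 and O5, the conjugated ester alkenes (hydrogenation, conjugate addition, E/Z isomerisation), lactonisation of C7 onto a free O5, and β-elimination of the C1 or C5 oxygen whenever C3 is a ketone. The difficulty is to tell apart three secondary oxygens that differ only in position, and, in a de novo route, to set a quaternary carbinol and three contiguous oxygenated centres in the right relative and absolute sense. The strategy rests on one observation: C7, C1 with O1, C2, C3, C6 and C5 are the six carbons of citric acid (central carbinol carbon, its carboxyl, two CH2–CO2H arms). Only C4 is missing, and it can be inserted between the two arm termini as a one-carbon unit that already carries the O4 coumaroyl ester, after which a C4–C5 aldol closes the ring.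

## Retrosynthetic reasoning

Protecting groups (18 from 17 from 16). The two phenols are masked as silyl ethers, and O1 and C7 together as the isopropylidene dioxolanone present since the first step. These O–Si and acetal C–O bonds are cut first in the retrosynthetic sense because 18 tolerates neither base (the C4 ester would move to O3) nor heat. Forward, fluoride under slightly acidic conditions gives 17 and aqueous acid then opens the dioxolanone.

C3–H (16 from 15). The C3 carbinol is traced back to a ketone. A carbonyl at C3 keeps the one secondary oxygen that must stay unacylated out of the acylation chemistry without a protecting group, and it is the function that makes C4 nucleophilic. Forward, hydride has to approach 15 from the equatorial side so that O3 becomes axial, cis to O4 and O1.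

O5–acyl (15 from 13 and 10). The C5 ester is cut at the acyl–oxygen bond, giving alcohol 13 and the protected acid 10, used as its chloride 14. The cut is made here and not at O4 because O5 is the only hydroxyl in 13, so the forward acylation needs no selectivity.

C4–C5 (13 from 12). This disconnection opens the ring. A retro-aldol at C4–C5 turns the cyclohexanone into keto aldehyde 12, in which the C3 ketone is flanked by a C4 methylene that already bears the ester oxygen, and C5 is an aldehyde. Cutting C1–C2 or C1–C6 instead would break the skeleton of 1, and C3–C4 offers no polar pairing. The gain is that one step forms the ring, the C4 and C5 stereocentres, and the differentiation of O3 (ketone), O4 (ester) and O5 (free hydroxyl). Forward, an amino acid catalyst must form the enamine toward C4, close the six-membered ring on the aldehyde, and set C4 and C5 in the right sense relative to C1.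

C5 oxidation level (12 from 11). The aldehyde is taken back to a thioester. A thioester survives acid chloride and diazoketone chemistry on the other arm and is reduced to the aldehyde under neutral conditions, so the reactive keto aldehyde appears only immediately before ring closure.

C4–O4 (11 from 7 and 10). The ester oxygen–C4 bond is cut to give diazoketone 7 and acid 10. Forward, a metal carbene from 7 inserts into the O–H bond of 10, so C4 acquires O4 and its acyl group in one operation and O4 never exists as a free hydroxyl.

C3–C4 (7 from 4 and 5, via 6). The one missing ring carbon is disconnected from the acid arm of 4. Forward, the acid chloride 6 acylates the diazo carbon of 5.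

C5–S and the origin of C1 chirality (4 from 3). Removing the thiol from 4 gives the achiral spiro anhydride 3, whose two carbonyl groups are enantiotopic. Forward, a chiral base catalyst must direct the thiol to one of them. This single step distinguishes the arm that becomes C6–C5 from the arm that becomes C2–C3–C4 and fixes the configuration of C1.

Anhydride and acetonide (3 from 2 from 1). The anhydride comes from diacid 2 by dehydration, and 2 from 1 by tying the tertiary hydroxyl and the central carboxyl into the dioxolanone. That ring protects both groups to the end and leaves the two arms as the only free acids.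

Phenol protection (10 from 8, via 9). The coumaroyl building block is traced to 8 by removal of the aryl silyl ether. The silyl ether prevents the phenol from competing in the O–H insertion and in the acylation.

## Alternatives that were turned down

Alternative 1: ring contraction by an Ireland–Claisen rearrangement. The disconnection is C1–C6. In the forward key step the O-silyl ketene acetal of the δ-lactone A2 ((5R,6R)-5-(tert-butyldimethylsilyloxy)-6-ethenyl-3-(methoxymethoxy)oxan-2-one), formed with LiN(SiMe3)2 and Me3SiCl, undergoes the [3,3] shift through the boat imposed by the lactone ring and gives the cyclohexene acid A1.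
- For: C1 is set stereospecifically from the secondary C–O stereocentre of A2 (the cis relationship of silyloxy and vinyl groups becomes O1 cis to O3), the carboxyl group emerges free, and the C4=C5 alkene marks the two carbons to be esterified.
- Against: A1 has neither O4 nor O5. They would have to be added to the alkene as a trans-diol of one defined sense. A syn-dihydroxylation gives the cis-diol, and epoxidation with hydrolytic opening needs both facial control and regioselective opening before any ester can be attached. A2 also needs its two stereocentres from a separate asymmetric sequence.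
- Comparison: on the control of C1 this alternative is stronger, because a sigmatropic transfer is stereospecific whereas the desymmetrisation of 3 depends on catalyst discrimination. The chosen route offers in exchange a ring closure that delivers O4 (already esterified) and O5 trans to each other with C3 distinguishable as a ketone, so the ring needs no oxidation after it is formed and only four steps follow the closure.

Alternative 2: late oxygenation of C1 on a shikimate. The disconnection is C1–O1. In the forward key step the free allylic C3 hydroxyl of the diester A4 (tert-butyl 4,5-di-O-[(E)-4-acetoxycinnamoyl]shikimate), made from (−)-shikimic acid A9, directs VO(acac)2/t-BuOOH to the C1=C2 alkene and gives the epoxide A3 with the oxirane cis to O3. Reductive opening at C2 would then leave the tertiary hydroxyl.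
- For: C3, C4 and C5 come from the chiral pool, the hydroxyl that must stay free serves as the directing group, its face is the face on which O1 is needed, and the sequence is short.
- Against: the C1=C2 alkene is conjugated with the ester and therefore electron-poor, a poor substrate for an electrophilic vanadium peroxo species even with hydroxyl direction. Basic nucleophilic epoxidation would move acyl groups onto O3 and strip the aryl acetates. The opening of A3 must break the C2–O bond and keep C1–O, but electron-transfer reagents cleave the α C–O bond of α,β-epoxy esters, and hydride reagents endanger the cinnamates. Making A4 also requires acylating O4 and O5 of A9 beside the reactive allylic O3.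
- Comparison: this alternative is shorter and safer for the C3–C5 configuration. Two consecutive steps, however, run against the intrinsic reactivity of the substrate, whereas the chosen route carries O1 from the start (it is the hydroxyl of 1) and concentrates its risk in one step with mechanistic precedent.

Alternative 3: aryl groups attached last. The disconnection is at the two aryl–Cβ bonds of the cinnamoyl units. In the forward key step the bis-acrylate A6 (1,3-O-(di-tert-butylsilylene)-4,5-di-O-acryloylquinic acid), made from (−)-quinic acid A8, undergoes two Mizoroki–Heck couplings with 4-iodophenol A7 under Pd(OAc)2/P(o-tol)3/Et3N to give A5. Fluoride then removes the silylene.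
- For: all four stereocentres come from A8. The silylene bridges the cis-diaxial O1 and O3, leaves exactly O4 and O5 for acylation, and excludes acyl migration during the basic coupling. The Heck reaction gives E alkenes and tolerates free phenols, so the sequence is about five steps.
- Against: selective formation of the 1,3-silylene on A8 beside the carboxylic acid and the 3,4- and 4,5-diols is not assured. Acrylate esters are prone to conjugate addition and polymerisation under hot amine base. The key step builds no ring and no stereocentre, so this is a semisynthesis that depends on the supply of A8 and cannot reach the enantiomer or ring-labelled material.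
- Comparison: this alternative is stronger in step count and in stereochemical security, and that is conceded. The chosen route offers a de novo construction from the achiral 1: either enantiomer is accessible by changing catalysts, isotopic labels can be placed in the ring from labelled 1, and the two acyl groups arrive in separate steps (steps 6 and 9), so mixed diesters are within reach.

Key step: step 8

Assumption: the sense of induction of the cinchona thiourea in step 3 cannot be read from the structures; the quinidine-derived catalyst is written, and its quinine-derived pseudoenantiomer is used instead if the thiol is delivered to the other arm.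

## Route

Step 1
Reactants: 1 citric acid
Product: 2 2,2'-(2,2-dimethyl-5-oxo-1,3-dioxolane-4,4-diyl)diacetic acid
Conditions: 2,2-dimethoxypropane (3 equiv), TsOH·H2O (cat.), acetone, rt
Reagents that add atoms: 2,2-dimethoxypropane, COC(C)(C)OC
Why: Acid-catalysed acetal exchange (acetonide formation of an α-hydroxy acid): the tertiary hydroxyl and the carboxyl on the same carbon close the five-membered dioxolanone, as with malic acid, and the two CH2CO2H arms stay free; no stereocentre is formed, the two arms are enantiotopic.

Step 2
Reactants: 2 2,2'-(2,2-dimethyl-5-oxo-1,3-dioxolane-4,4-diyl)diacetic acid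
Product: 3 2,2-dimethyl-1,3,8-trioxaspiro[4.5]decane-4,7,9-trione
Conditions: Ac2O, 50 °C; concentrate
Reagents that add atoms: none
Why: Dehydration of a glutaric-type diacid to the six-membered cyclic anhydride; the dioxolanone is inert to acetic anhydride, and the product is an achiral spiro anhydride with two enantiotopic carbonyl groups.

Step 3
Reactants: 3 2,2-dimethyl-1,3,8-trioxaspiro[4.5]decane-4,7,9-trione
Product: 4 2-[(4S)-4-[2-(ethylsulfanyl)-2-oxoethyl]-2,2-dimethyl-5-oxo-1,3-dioxolan-4-yl]acetic acid
Conditions: EtSH (1.5 equiv), N-[3,5-bis(trifluoromethyl)phenyl]-N′-[(9R)-6′-methoxycinchonan-9-yl]thiourea (10 mol%), t-BuOMe, −30 °C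
Reagents that add atoms: ethanethiol, CCS
Why: Organocatalytic enantioselective thiolysis (desymmetrisation) of a prochiral glutaric anhydride: the thiourea binds the anhydride, the quinuclidine nitrogen activates the thiol, and attack on one of the two enantiotopic carbonyl groups sets the quaternary carbon, the future C1; the anhydride carbonyls are far more electrophilic than the dioxolanone.

Step 4
Reactants: 4 2-[(4S)-4-[2-(ethylsulfanyl)-2-oxoethyl]-2,2-dimethyl-5-oxo-1,3-dioxolan-4-yl]acetic acid; 5 (trimethylsilyl)diazomethane
Product: 7 S-ethyl 2-[(4S)-4-(3-diazo-2-oxopropyl)-2,2-dimethyl-5-oxo-1,3-dioxolan-4-yl]ethanethioate, via acid chloride 6 (not isolated)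
Conditions: (COCl)2, DMF (cat.), CH2Cl2, 0 °C to rt, concentrate; then 5 (2.2 equiv), MeCN/THF, 0 °C to rt
Reagents that add atoms: none
Why: Acid chloride formation followed by C-acylation of the diazoalkane (first half of an Arndt–Eistert sequence); the silyl group leaves as the silyl chloride and the diazo carbon becomes the future C4; the thioester arm and the stereocentre are not involved, and the acid chloride is used cold and at once to avoid exchange between the two arms.

Step 5
Reactants: 8 p-coumaric acid
Product: 10 (E)-3-[4-(tert-butyldimethylsilyloxy)phenyl]prop-2-enoic acid, via bis-silyl derivative 9 (not isolated)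
Conditions: TBSCl (2.3 equiv), imidazole (4.5 equiv), DMF, rt; then AcOH/THF/H2O, rt
Reagents that add atoms: tert-butyldimethylsilyl chloride, CC(C)(C)[Si](C)(C)Cl
Why: Silylation of phenol and carboxylic acid, then selective hydrolysis of the much more labile silyl ester; the aryl silyl ether is stable to dilute acetic acid.

Step 6
Reactants: 7 S-ethyl 2-[(4S)-4-(3-diazo-2-oxopropyl)-2,2-dimethyl-5-oxo-1,3-dioxolan-4-yl]ethanethioate; 10 (E)-3-[4-(tert-butyldimethylsilyloxy)phenyl]prop-2-enoic acid
Product: 11 3-[(4S)-4-[2-(ethylsulfanyl)-2-oxoethyl]-2,2-dimethyl-5-oxo-1,3-dioxolan-4-yl]-2-oxopropyl (E)-3-[4-(tert-butyldimethylsilyloxy)phenyl]prop-2-enoate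
Conditions: Rh2(OAc)4 (1 mol%), CH2Cl2, rt, slow addition of 7 to 10 (1.5 equiv)
Reagents that add atoms: none
Why: Rhodium carbenoid O–H insertion into a carboxylic acid, a general route to acyloxymethyl ketones; excess acid and slow addition of the diazoketone favour the intermolecular insertion over carbene dimerisation or attack of the dioxolanone oxygens, and the electron-poor cinnamate alkene is a poor partner for cyclopropanation.

Step 7
Reactants: 11 3-[(4S)-4-[2-(ethylsulfanyl)-2-oxoethyl]-2,2-dimethyl-5-oxo-1,3-dioxolan-4-yl]-2-oxopropyl (E)-3-[4-(tert-butyldimethylsilyloxy)phenyl]prop-2-enoate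
Product: 12 3-[(4R)-2,2-dimethyl-5-oxo-4-(2-oxoethyl)-1,3-dioxolan-4-yl]-2-oxopropyl (E)-3-[4-(tert-butyldimethylsilyloxy)phenyl]prop-2-enoate
Conditions: Et3SiH (3 equiv), palladium on carbon (10% Pd/C, 5 mol% Pd), acetone, rt
Reagents that add atoms: none
Why: Fukuyama reduction: the C–S bond adds to zerovalent palladium, the silane delivers hydride and the aldehyde is released without over-reduction; ketone, esters, dioxolanone and silyl ether do not react, and the sulfur-moderated catalyst, the aprotic solvent and a short reaction time are relied on to spare the cinnamate alkene.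

Step 8
Reactants: 12 3-[(4R)-2,2-dimethyl-5-oxo-4-(2-oxoethyl)-1,3-dioxolan-4-yl]-2-oxopropyl (E)-3-[4-(tert-butyldimethylsilyloxy)phenyl]prop-2-enoate
Product: 13 4-O-[(E)-4-(tert-butyldimethylsilyloxy)cinnamoyl]-3-dehydroquinic acid 1,7-acetonide
Conditions: (S)-proline (30 mol%), DMSO, rt, 0.05 M
Reagents that add atoms: none
Why: (S)-Proline condenses with the C3 ketone and the enamine forms toward C4, the more acidic carbon that bears the ester oxygen; an enamine toward C2 or at the aldehyde is unproductive because neither can reach a ketone or aldehyde carbonyl through a ring larger than four atoms. The closest known reaction types are the proline-catalysed intramolecular enolendo aldol (Hajos–Parrish–Eder–Sauer–Wiechert reaction) and proline aldols of α-oxygenated ketone donors such as hydroxyacetone. C4 attacks the aldehyde carbon C5 in a 6-(enolendo)-exo-trig closure through a half-chair, while the carboxylic acid of the catalyst hydrogen-bonds to the aldehyde oxygen. C4: the ester oxygen should sit trans to nitrogen in the enamine, as the hydroxyl of hydroxyacetone does, and the catalyst carboxyl group directs the aldehyde to one enamine face, which should give 4S with the C4–O bond pseudo-axial on the closing ring. C5: the aldehyde must keep C6 in the ring and turn its oxygen toward the carboxylic acid, so the C5–O bond is pseudo-axial as well and anti to C4–O, which should give 5R and the trans arrangement; ring inversion after closure places O4, O5 and C7 equatorial. The selectivity the step needs is the sense of this trans pair relative to C1: the catalyst-preferred 4S,5R pair has the developing O5 syn to the planar dioxolanone carbonyl carbon C7 rather than to O1, an arrangement of low steric cost that is the natural O5/C7 cis relationship, so (S)-proline is expected to be the matched enantiomer. High dilution suppresses intermolecular aldol reactions of the aldehyde, and the product leaves the step with O4 esterified, O5 as the only free hydroxyl and C3 still a ketone.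

Step 9
Reactants: 13 4-O-[(E)-4-(tert-butyldimethylsilyloxy)cinnamoyl]-3-dehydroquinic acid 1,7-acetonide; 10 (E)-3-[4-(tert-butyldimethylsilyloxy)phenyl]prop-2-enoic acid
Product: 15 4,5-di-O-[(E)-4-(tert-butyldimethylsilyloxy)cinnamoyl]-3-dehydroquinic acid 1,7-acetonide, via acid chloride 14 (not isolated)
Conditions: 10, (COCl)2, DMF (cat.), CH2Cl2, 0 °C to rt, concentrate; then 13, pyridine, CH2Cl2, −20 to 0 °C
Reagents that add atoms: none
Why: Acylation of a secondary alcohol with an acid chloride under pyridine; O5 is the only hydroxyl in 13, so no selectivity is needed, and a shift of the C4 ester to O5 before acylation would lead to the same diester; weak base and low temperature are chosen because the product is a β-acyloxy ketone.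

Step 10
Reactants: 15 4,5-di-O-[(E)-4-(tert-butyldimethylsilyloxy)cinnamoyl]-3-dehydroquinic acid 1,7-acetonide
Product: 16 4,5-di-O-[(E)-4-(tert-butyldimethylsilyloxy)cinnamoyl]quinic acid 1,7-acetonide
Conditions: LiBH(s-Bu)3 (1.1 equiv), THF, −78 °C; AcOH quench at −78 °C
Reagents that add atoms: none
Why: Reduction of a cyclohexanone with a bulky trialkylborohydride: attack from the equatorial direction, reinforced by the axial oxygen on C1 that blocks the axial path, should give the axial alcohol (3R), cis to O4 and O1; the ketone, activated by the α-acyloxy group, reacts far faster than esters, enoates or the dioxolanone at −78 °C, and the cold acidic quench limits acyl migration.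

Step 11
Reactants: 16 4,5-di-O-[(E)-4-(tert-butyldimethylsilyloxy)cinnamoyl]quinic acid 1,7-acetonide
Product: 17 1,7-acetonide of the target
Conditions: Et3N·3HF, THF, 0 °C to rt
Reagents that add atoms: none
Why: Fluoride cleavage of aryl silyl ethers under mildly acidic conditions, at which neither acyl migration nor opening of the dioxolanone is expected.

Step 12
Reactants: 17 1,7-acetonide of the target
Product: 18 target
Conditions: TFA/H2O (4:1), 0 °C to rt; lyophilise, reverse-phase chromatography
Reagents that add atoms: water, O
Why: Acid hydrolysis of the isopropylidene acetal–ester (dioxolanone) releases the tertiary hydroxyl and the carboxylic acid; the acidic medium and short contact keep both esters in place.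

## Compound list

1 | citric acid | OC(=O)CC(O)(CC(=O)O)C(=O)O | starting material
2 | 2,2'-(2,2-dimethyl-5-oxo-1,3-dioxolane-4,4-diyl)diacetic acid | CC1(C)OC(=O)C(CC(=O)O)(CC(=O)O)O1 | intermediate
3 | 2,2-dimethyl-1,3,8-trioxaspiro[4.5]decane-4,7,9-trione | CC1(C)OC(=O)C2(CC(=O)OC(=O)C2)O1 | intermediate
4 | 2-[(4S)-4-[2-(ethylsulfanyl)-2-oxoethyl]-2,2-dimethyl-5-oxo-1,3-dioxolan-4-yl]acetic acid | OC(=O)C[C@@](O1)(C(=O)OC1(C)C)CC(=O)SCC | intermediate
5 | (trimethylsilyl)diazomethane | C[Si](C)(C)C=[N+]=[N-] | starting material
6 | S-ethyl 2-[(4R)-4-(2-chloro-2-oxoethyl)-2,2-dimethyl-5-oxo-1,3-dioxolan-4-yl]ethanethioate | ClC(=O)C[C@@](O1)(C(=O)OC1(C)C)CC(=O)SCC | intermediate (not isolated)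
7 | S-ethyl 2-[(4S)-4-(3-diazo-2-oxopropyl)-2,2-dimethyl-5-oxo-1,3-dioxolan-4-yl]ethanethioate | [N-]=[N+]=CC(=O)C[C@@](O1)(C(=O)OC1(C)C)CC(=O)SCC | intermediate
8 | p-coumaric acid, (E)-3-(4-hydroxyphenyl)prop-2-enoic acid | O=C(O)/C=C/c1ccc(O)cc1 | starting material
9 | tert-butyldimethylsilyl (E)-3-[4-(tert-butyldimethylsilyloxy)phenyl]prop-2-enoate | CC(C)(C)[Si](C)(C)OC(=O)/C=C/c1ccc(O[Si](C)(C)C(C)(C)C)cc1 | intermediate (not isolated)
10 | (E)-3-[4-(tert-butyldimethylsilyloxy)phenyl]prop-2-enoic acid | O=C(O)/C=C/c1ccc(O[Si](C)(C)C(C)(C)C)cc1 | intermediate
11 | 3-[(4S)-4-[2-(ethylsulfanyl)-2-oxoethyl]-2,2-dimethyl-5-oxo-1,3-dioxolan-4-yl]-2-oxopropyl (E)-3-[4-(tert-butyldimethylsilyloxy)phenyl]prop-2-enoate | O=C(/C=C/c1ccc(O[Si](C)(C)C(C)(C)C)cc1)OCC(=O)C[C@@](O2)(C(=O)OC2(C)C)CC(=O)SCC | intermediate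
12 | 3-[(4R)-2,2-dimethyl-5-oxo-4-(2-oxoethyl)-1,3-dioxolan-4-yl]-2-oxopropyl (E)-3-[4-(tert-butyldimethylsilyloxy)phenyl]prop-2-enoate | O=C(/C=C/c1ccc(O[Si](C)(C)C(C)(C)C)cc1)OCC(=O)C[C@@](O2)(C(=O)OC2(C)C)CC=O | intermediate
13 | 4-O-[(E)-4-(tert-butyldimethylsilyloxy)cinnamoyl]-3-dehydroquinic acid 1,7-acetonide; quinic acid numbering, (1R,4S,5R); O1 and C7 tied as a spiro 2,2-dimethyl-1,3-dioxolan-4-one, C3 ketone, O5 free, trans to O4 and cis to C7 | O=C(/C=C/c1ccc(O[Si](C)(C)C(C)(C)C)cc1)O[C@@H]2C(=O)C[C@@](O3)(C(=O)OC3(C)C)C[C@H]2O | intermediate
14 | (E)-3-[4-(tert-butyldimethylsilyloxy)phenyl]prop-2-enoyl chloride | O=C(Cl)/C=C/c1ccc(O[Si](C)(C)C(C)(C)C)cc1 | intermediate (not isolated)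
15 | 4,5-di-O-[(E)-4-(tert-butyldimethylsilyloxy)cinnamoyl]-3-dehydroquinic acid 1,7-acetonide; (1R,4S,5R) | O=C(/C=C/c1ccc(O[Si](C)(C)C(C)(C)C)cc1)O[C@@H]2C(=O)C[C@@](O3)(C(=O)OC3(C)C)C[C@H]2OC(=O)/C=C/c4ccc(O[Si](C)(C)C(C)(C)C)cc4 | intermediate
16 | 4,5-di-O-[(E)-4-(tert-butyldimethylsilyloxy)cinnamoyl]quinic acid 1,7-acetonide; (1S,3R,4R,5R), axial 3-hydroxyl cis to O4 and O1 | O=C(/C=C/c1ccc(O[Si](C)(C)C(C)(C)C)cc1)O[C@@H]2[C@H](O)C[C@@](O3)(C(=O)OC3(C)C)C[C@H]2OC(=O)/C=C/c4ccc(O[Si](C)(C)C(C)(C)C)cc4 | intermediate
17 | 1,7-acetonide of the target; (1S,3R,4R,5R) | O=C(/C=C/c1ccc(O)cc1)O[C@@H]2[C@H](O)C[C@@](O3)(C(=O)OC3(C)C)C[C@H]2OC(=O)/C=C/c4ccc(O)cc4 | intermediate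
18 | (1S,3R,4R,5R)-1,3-dihydroxy-4,5-bis{[(E)-3-(4-hydroxyphenyl)prop-2-enoyl]oxy}cyclohexane-1-carboxylic acid | O=C(/C=C/c1ccc(O)cc1)O[C@@H]1[C@H](O)C[C@@](O)(C(=O)O)C[C@H]1OC(=O)/C=C/c1ccc(O)cc1 | target

## Step count and least certain steps

Total step count: 12. Longest linear sequence: 11 steps (1 to 2, 3, 4, 7, 11, 12, 13, 15, 16, 17 and 18; step 5 is a one-step side branch).

Step 8 (key step). Three things may go wrong.
- The catalyst may condense preferentially with the more electrophilic aldehyde. The resulting enamine cannot cyclise and would lead to β-elimination of the C1 oxygen or to intermolecular aldol reaction.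
- The activated α-keto ester may transfer its acyl group to the catalyst nitrogen, so that the donor is consumed and the catalyst deactivated.
- The catalyst preference may be mismatched with the C1 centre, giving poor facial selectivity. The first remedy is (R)-proline.

The fallback replaces the ester on C4 by an ether, a donor type with precedent in amine-catalysed aldol reactions. It sets out from 7 and returns at 15.
- O–H insertion of 7 into 4-methoxybenzyl alcohol with Rh2(OAc)4 gives the 4-methoxybenzyloxymethyl ketone thioester F1.
- Fukuyama reduction gives the keto aldehyde F2.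
- The (S)-proline aldol gives 4-O-(4-methoxybenzyl)-3-dehydroquinic acid 1,7-acetonide F3.
- 2,3-Dichloro-5,6-dicyano-1,4-benzoquinone in wet CH2Cl2 removes the ether to give 3-dehydroquinic acid 1,7-acetonide F4.
- Double acylation of F4 with 14 (made as in step 9) under pyridine gives 15.

Step 3. Enantiotopic discrimination may be poor, because the two substituents on the prochiral carbon (ring oxygen and ring carbonyl) are similar in size, and the product may erode by reversible reclosure to the anhydride under the basic catalyst. The fallback replaces catalyst control by auxiliary control with separation. It sets out from 3 and returns at 4.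
- Opening of 3 with (R)-1-(naphthalen-1-yl)ethanol and 4-(dimethylamino)pyridine at −40 °C gives, after separation of diastereomers, the 1-(naphthalen-1-yl)ethyl hemiester F5. The enantiomer of the alcohol is chosen so that the ester sits on the arm destined to become the ketone.
- Thioesterification of the free acid with ethanethiol, N-(3-dimethylaminopropyl)-N′-ethylcarbodiimide and 4-(dimethylamino)pyridine gives the ester thioester F6.
- Ionic hydrogenolysis of the benzylic ester with TFA/Et3SiH gives 4.

Step 6. The rhodium carbenoid may be diverted into intramolecular ylide formation with the dioxolanone oxygens or into addition to the electron-rich silyloxyarene. The fallback avoids carbenes altogether. It sets out from 7 and returns at 11: aqueous HBr in ether at 0 °C converts 7 into the bromomethyl ketone F7, and displacement by the carboxylate of 10 (i-Pr2NEt, acetone, rt) gives 11.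

Step 7. Palladium hydride species may reduce the conjugated alkene of the cinnamate before the thioester is consumed. The fallback changes the order so that the reduction is run before the unsaturated ester is present. It sets out from 7 and returns at 12.
- Rh2(OAc)4 in wet THF (O–H insertion into water) gives the hydroxymethyl ketone thioester F8.
- Fukuyama reduction gives the hydroxy keto aldehyde F9.
- Acylation of the primary hydroxyl with 14 and pyridine at −20 °C gives 12.

Step 9. Base-induced β-elimination of the new C5 ester across C4–C5 may occur, since the product is a β-acyloxy ketone with an acidic C4–H. The fallback removes the ketone first. It sets out from 13 and returns at 16.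
- Evans–Saksena reduction with Me4NBH(OAc)3 in AcOH/MeCN at −20 °C delivers hydride from the face of the C5 hydroxyl and should give the 3,5-anti diol, 4-O-[(E)-4-(tert-butyldimethylsilyloxy)cinnamoyl]quinic acid 1,7-acetonide F10.
- One equivalent of 14 with pyridine at −30 °C should then acylate the equatorial O5 in preference to the axial O3, which is shielded by the syn-axial O1, and give 16.

Step 10. The C4 ester may migrate onto the new cis C3 alkoxide before the quench, and the hydride may add in a conjugate sense to a cinnamate. The fallback, from 15 to 16 with no new compound, is an enzymatic reduction: a ketoreductase from a screening panel with NADPH and glucose dehydrogenase recycling, in phosphate buffer at pH 6.5 with DMSO as cosolvent. It delivers hydride under enzyme control at neutral pH, where no alkoxide is formed.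

## Further compounds

F1 | step 8 | S-ethyl 2-[(4S)-4-{3-[(4-methoxyphenyl)methoxy]-2-oxopropyl}-2,2-dimethyl-5-oxo-1,3-dioxolan-4-yl]ethanethioate | COc1ccc(COCC(=O)C[C@@](O2)(C(=O)OC2(C)C)CC(=O)SCC)cc1
F2 | step 8 | 2-[(4R)-4-{3-[(4-methoxyphenyl)methoxy]-2-oxopropyl}-2,2-dimethyl-5-oxo-1,3-dioxolan-4-yl]acetaldehyde | COc1ccc(COCC(=O)C[C@@](O2)(C(=O)OC2(C)C)CC=O)cc1
F3 | step 8 | 4-O-(4-methoxybenzyl)-3-dehydroquinic acid 1,7-acetonide, (1R,4S,5R) | COc1ccc(CO[C@@H]2C(=O)C[C@@](O3)(C(=O)OC3(C)C)C[C@H]2O)cc1
F4 | step 8 | 3-dehydroquinic acid 1,7-acetonide, (1R,4S,5R) | O[C@@H]1C(=O)C[C@@](O2)(C(=O)OC2(C)C)C[C@H]1O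
F5 | step 3 | 2-[(4R)-2,2-dimethyl-4-{2-[(1R)-1-(naphthalen-1-yl)ethoxy]-2-oxoethyl}-5-oxo-1,3-dioxolan-4-yl]acetic acid | C[C@@H](OC(=O)C[C@@](O1)(C(=O)OC1(C)C)CC(=O)O)c1cccc2ccccc12
F6 | step 3 | (1R)-1-(naphthalen-1-yl)ethyl 2-[(4S)-4-[2-(ethylsulfanyl)-2-oxoethyl]-2,2-dimethyl-5-oxo-1,3-dioxolan-4-yl]acetate | C[C@@H](OC(=O)C[C@@](O1)(C(=O)OC1(C)C)CC(=O)SCC)c1cccc2ccccc12
F7 | step 6 | S-ethyl 2-[(4S)-4-(3-bromo-2-oxopropyl)-2,2-dimethyl-5-oxo-1,3-dioxolan-4-yl]ethanethioate | BrCC(=O)C[C@@](O1)(C(=O)OC1(C)C)CC(=O)SCC
F8 | step 7 | S-ethyl 2-[(4S)-4-(3-hydroxy-2-oxopropyl)-2,2-dimethyl-5-oxo-1,3-dioxolan-4-yl]ethanethioate | OCC(=O)C[C@@](O1)(C(=O)OC1(C)C)CC(=O)SCC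
F9 | step 7 | 2-[(4R)-4-(3-hydroxy-2-oxopropyl)-2,2-dimethyl-5-oxo-1,3-dioxolan-4-yl]acetaldehyde | OCC(=O)C[C@@](O1)(C(=O)OC1(C)C)CC=O
F10 | step 9 | 4-O-[(E)-4-(tert-butyldimethylsilyloxy)cinnamoyl]quinic acid 1,7-acetonide, natural quinic acid configuration, O3 and O5 free | O=C(/C=C/c1ccc(O[Si](C)(C)C(C)(C)C)cc1)O[C@@H]2[C@H](O)C[C@@](O3)(C(=O)OC3(C)C)C[C@H]2O
F0 | step 10 | none | none
A1 | alternative 1 | (1R,3R)-3-(tert-butyldimethylsilyloxy)-1-(methoxymethoxy)cyclohex-4-ene-1-carboxylic acid | C1=C[C@H](O[Si](C)(C)C(C)(C)C)C[C@@](OCOC)(C(=O)O)C1
A2 | alternative 1 | (5R,6R)-5-(tert-butyldimethylsilyloxy)-6-ethenyl-3-(methoxymethoxy)oxan-2-one | C=C[C@H]1OC(=O)C(OCOC)C[C@H]1O[Si](C)(C)C(C)(C)C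
A3 | alternative 2 | tert-butyl 4,5-di-O-[(E)-4-acetoxycinnamoyl]-1,2-epoxy-3-hydroxycyclohexane-1-carboxylate, oxirane cis to O3 | O=C(/C=C/c1ccc(OC(C)=O)cc1)O[C@@H]2[C@H](O)[C@@H]3O[C@]3(C(=O)OC(C)(C)C)C[C@H]2OC(=O)/C=C/c4ccc(OC(C)=O)cc4
A4 | alternative 2 | tert-butyl 4,5-di-O-[(E)-4-acetoxycinnamoyl]shikimate | O=C(/C=C/c1ccc(OC(C)=O)cc1)O[C@@H]2[C@H](O)C=C(C(=O)OC(C)(C)C)C[C@H]2OC(=O)/C=C/c3ccc(OC(C)=O)cc3
A5 | alternative 3 | 1,3-O-(di-tert-butylsilylene) derivative of the target | O=C(/C=C/c1ccc(O)cc1)O[C@@H]2[C@H]3C[C@@](O[Si](C(C)(C)C)(C(C)(C)C)O3)(C(=O)O)C[C@H]2OC(=O)/C=C/c4ccc(O)cc4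
A6 | alternative 3 | 1,3-O-(di-tert-butylsilylene)-4,5-di-O-acryloylquinic acid | C=CC(=O)O[C@@H]1[C@H]2C[C@@](O[Si](C(C)(C)C)(C(C)(C)C)O2)(C(=O)O)C[C@H]1OC(=O)C=C
A7 | alternative 3 | 4-iodophenol | Oc1ccc(I)cc1
A8 | alternative 3 | (−)-quinic acid | O[C@@H]1[C@H](O)C[C@@](O)(C(=O)O)C[C@H]1O
A9 | alternative 2 | (−)-shikimic acid | O[C@@H]1[C@H](O)C=C(C(=O)O)C[C@H]1O
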